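Thursday's flask is reckoned through G rather than through E, because its charge of G, 0.330 M, stands below the 3.00 M of E, and this makes G the limiting reagent of E + G → Q.

| flask | E | G | time |
|---|---|---|---|
| Sunday's | 1.00 M | 1.00 M |  |
| Wednesday's | 3.00 M | 1.00 M |  |
| Thursday's | 3.00 M | 0.330 M | 6.2 h |

| run | time / h | [Q] / M |
|---|---|---|
| Sunday's run | 0.25 | 0.032 |
| Sunday's run | 0.47 | 0.060 |
| Sunday's run | 0.90 | 0.128 |
| Sunday's run | 1.7 | 0.213 |
| Sunday's run | 3.3 | 0.298 |
| Sunday's run | 6.2 | 0.334 |
| Wednesday's run | 0.25 | 0.061 |
| Wednesday's run | 0.47 | 0.147 |
| Wednesday's run | 0.90 | 0.285 |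
| Wednesday's run | 1.7 | 0.431 |
| Wednesday's run | 3.3 | 0.559 |
| Wednesday's run | 6.2 | 0.630 |

(each reading ± 0.005 M)

- Overall: E + G -> Q.
- Constant volume, constant temperature.
- "The second partner" is G.
- An order is taken over about fifteen percent of the charge, up and down.

- the exponent of [E] in the starting rate at the charge of the Sunday's run (at the point where two percent of the E have become Q) (one fixed amount of Q, the same in the runs compared)
- Q in the Thursday's run at 6.2 h, as a share of the E charged

A bench rule serves here: if the rate is first order in a reagent, then at one course of E and one time the same share of that reagent is spent, whatever its charge. Wednesday's flask has Thursday's charge of E and reaches 0.630 M of Q from 1.00 M of G at 6.2 h, which is 63.0%. This is the spent share of G, cQ at that time over the cG charged. Applied to Thursday's flask, my rule gives 0.208 M, or 6.93% of the E charged.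

The rule has a border. Both earlier flasks hold the same cG at the start, so first order in G is assumed, not read. Thursday's charge of G is lower by a factor of 3.03, so Q can draw at most 11.0% of Thursday's E, while Q in Wednesday's flask at 6.2 h reads 21.0% of that flask's E. The course of E can therefore differ between these two flasks. Sunday's spent share at 6.2 h, 33.4%, stands below Wednesday's with the same cG and less E charged, so the share rises with the charge of E in these two flasks, and my figure may lean low.

The forecast holds that the plateau quotient “points to an equilibrium”. It gives 7.3%, above my figure, and an exponent of 0.8.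

Thursday's flask gives 8.60% of its E as Q at 6.2 h, and the exponent of cE in the starting rate at Sunday's charge is 0.62.

    E ⇌ Z (1.440 h⁻¹, 0.9792 h⁻¹)
    Z + G → Q (0.7596 L mol⁻¹ h⁻¹)
    E → Gy (0.6516 h⁻¹)
    2 E → Xi (0.5904 L mol⁻¹ h⁻¹)

Where the same small amount of Q had been made, Wednesday's rate stood at 1.9 times Sunday's. In Thursday's flask the spent share of G at 6.2 h is 78.2%, above the 63.0% read in Wednesday's flask, with 0.0720 M of G remaining.

All runs were computed for an exercise; the scatter is artificial.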